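**Plan**
- Enabling feature: the lactone carbonyl C12 lies between O6 and the exo-methylene carbon C11, so the α-methylene-γ-butyrolactone fused trans at C6/C7 of the ten-membered ring equals a trans C6-hydroxy/C7-ethynyl pair plus one CO (C14 acid on C10, C15 methyl on C4, angelates on O8/O9).
- Retrosynthesis: cut O6–C12 and C11–C12 (CO out), then the O8/O9 esters, then C5–C6 of the carbocycle (Z-alkenyl iodide + aldehyde), then C1=C10 (aldol/elimination), C9–C10 (acetate aldol), C7–C11 (alkynyl opening of an epoxide) and C2–C3 (allylic alkylation).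
- Forward: the C6–C9 triad is made first, C10/C14 and then the C1–C5 iodoalkene arm are added, the ten-membered ring closes by Ni/Cr coupling, and the lactone ring closes last by CO insertion.
- Stereochemistry: C7/C8 from a Sharpless epoxide opened with inversion, C9 by 1,2-chelation control, C6 by Felkin-type addition in the ring closure; 4Z alkene from anti-carbomagnesiation, 1(10)E enoate by E1cB elimination, angelate geometry from angelic acid.

Key step: step 22

Remark: germacrane numbering is used for all intermediates (ring C1–C10, C11–C13 lactone carbons, C14 acid, C15 methyl); the CIP label at C7 changes along the route only because substituent priorities change.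

**Step 1**
Reactants: 1 prop-2-yn-1-ol (propargyl alcohol)
Product: 3 (Z)-3-iodo-2-methylprop-2-en-1-ol, via alkenylmagnesium chelate 2 (not isolated)
Conditions: MeMgBr (3 equiv), CuI (10 mol %), THF, −10 °C → rt; then I2, −10 °C
Reagents that add atoms: methylmagnesium bromide C[Mg]Br; iodine II
Why: Copper-catalysed, alkoxide-directed anti-carbomagnesiation (Duboudin reaction) puts methyl on the internal carbon and magnesium on the terminal carbon cis to the CH2O arm in a five-membered chelate, and iodinolysis with retention gives the Z-iodoalkene that becomes C4=C5.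

**Step 2**
Reactants: 3 (Z)-3-iodo-2-methylprop-2-en-1-ol
Product: 4 (Z)-3-bromo-1-iodo-2-methylprop-1-ene
Conditions: PBr3, Et2O, 0 °C
Reagents that add atoms: phosphorus tribromide BrP(Br)Br
Why: PBr3 converts the primary allylic alcohol into the bromide through a phosphite ester and SN2 displacement, and the alkenyl iodide and its geometry are not involved.

**Step 3**
Reactants: 4 (Z)-3-bromo-1-iodo-2-methylprop-1-ene; 5 acetaldehyde N,N-dimethylhydrazone
Product: 7 (Z)-5-iodo-4-methylpent-4-enal, via hydrazone 6 (not isolated)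
Conditions: 5, LDA, THF, 0 °C; then 4, −78 → 0 °C; then aq. oxalic acid, Et2O, rt
Reagents that add atoms: water O
Why: The lithiated hydrazone (Corey–Enders aza-enolate alkylation) displaces the allylic bromide by SN2 without halogen–metal exchange at the alkenyl iodide, and two-phase hydrolysis releases the aldehyde that carries C1–C5 and C15.

**Step 4**
Reactants: 8 (E)-but-2-ene-1,4-diol
Product: 9 (E)-4-[(4-methoxybenzyl)oxy]but-2-en-1-ol
Conditions: NaH (1 equiv), PMBCl, Bu4NI (cat.), THF, 0 °C → rt (8 in excess)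
Reagents that add atoms: 4-methoxybenzyl chloride COc1ccc(CCl)cc1
Why: Williamson etherification of the mono-alkoxide, with the diol in excess, gives the mono-PMB ether and keeps one allylic hydroxyl free for the directed epoxidation.

**Step 5**
Reactants: 9 (E)-4-[(4-methoxybenzyl)oxy]but-2-en-1-ol
Product: 10 [(2R,3R)-3-{[(4-methoxybenzyl)oxy]methyl}oxiran-2-yl]methanol
Conditions: Ti(OiPr)4 (cat.), D-(−)-diethyl tartrate, t-BuOOH, 4 Å MS, CH2Cl2, −20 °C
Reagents that add atoms: tert-butyl hydroperoxide CC(C)(C)OO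
Why: Sharpless asymmetric epoxidation of the E-allylic alcohol with the titanium/D-(−)-tartrate catalyst delivers oxygen to one enantioface and gives the trans (2R,3R)-epoxide, which fixes C8 and sets up C7.

**Step 6**
Reactants: 10 [(2R,3R)-3-{[(4-methoxybenzyl)oxy]methyl}oxiran-2-yl]methanol; 11 ethynyltrimethylsilane
Product: 13 (2S,3S)-3-{[(4-methoxybenzyl)oxy]methyl}-5-(trimethylsilyl)pent-4-yne-1,2-diol, via alkynylalane 12 (not isolated)
Conditions: 11, n-BuLi, toluene, 0 °C; Et2AlCl; then 10, 0 °C → rt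
Reagents that add atoms: none
Why: The alkynylalane, bound to the C9 alkoxide, opens the 2,3-epoxy alcohol at the distal carbon C7 with SN2 inversion (aluminium-directed C3-selective epoxide opening), so the alkyne is placed anti to the C8 hydroxyl and a 1,2-diol results.

**Step 7**
Reactants: 13 (2S,3S)-3-{[(4-methoxybenzyl)oxy]methyl}-5-(trimethylsilyl)pent-4-yne-1,2-diol
Product: 14 (2S,3S)-3-{[(4-methoxybenzyl)oxy]methyl}-1,2-bis(triethylsilyloxy)-5-(trimethylsilyl)pent-4-yne
Conditions: TESCl (2.5 equiv), imidazole, CH2Cl2, 0 °C → rt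
Reagents that add atoms: chlorotriethylsilane CC[Si](Cl)(CC)CC
Why: Standard silylation of both hydroxyls, each with its own equivalent of the chlorosilane, prepares the primary silyl ether for direct oxidation and leaves a small, chelating silyloxy group on C8.

**Step 8**
Reactants: 14 (2S,3S)-3-{[(4-methoxybenzyl)oxy]methyl}-1,2-bis(triethylsilyloxy)-5-(trimethylsilyl)pent-4-yne
Product: 15 (2S,3S)-3-{[(4-methoxybenzyl)oxy]methyl}-2-(triethylsilyloxy)-5-(trimethylsilyl)pent-4-ynal
Conditions: (COCl)2, DMSO, CH2Cl2, −78 → −30 °C; then Et3N, −78 → 0 °C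
Reagents that add atoms: none
Why: Under Swern conditions the unhindered primary triethylsilyl ether is cleaved by the chlorosulfonium salt and oxidised to the aldehyde while the secondary silyl ether stays (selective oxidative desilylation of primary TES ethers), and the low temperature protects the C8 stereocentre.

**Step 9**
Reactants: 16 tert-butyl acetate
Product: 17 tert-butyl[(1-tert-butoxyvinyl)oxy]dimethylsilane
Conditions: LDA, THF, −78 °C; TBSCl, DMPU, −78 °C → rt
Reagents that add atoms: tert-butyldimethylsilyl chloride CC(C)(C)[Si](C)(C)Cl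
Why: O-Silylation of the lithium enolate of tert-butyl acetate gives the ketene silyl acetal needed for a Lewis acid mediated aldol addition.

**Step 10**
Reactants: 15 (2S,3S)-3-{[(4-methoxybenzyl)oxy]methyl}-2-(triethylsilyloxy)-5-(trimethylsilyl)pent-4-ynal; 17 tert-butyl[(1-tert-butoxyvinyl)oxy]dimethylsilane
Product: 18 tert-butyl (3S,4S,5S)-3-hydroxy-5-{[(4-methoxybenzyl)oxy]methyl}-4-(triethylsilyloxy)-7-(trimethylsilyl)hept-6-ynoate
Conditions: Me2AlCl (2.5 equiv), CH2Cl2, −78 °C; aq. Rochelle salt work-up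
Reagents that add atoms: none
Why: Mukaiyama aldol addition under 1,2-chelation control, in which Me2AlCl bridges the aldehyde oxygen and the α-silyloxy oxygen and the ketene acetal attacks the chelate on the face away from the C7 branch, should give the 8,9-syn pattern with C9 (S).

**Step 11**
Reactants: 18 tert-butyl (3S,4S,5S)-3-hydroxy-5-{[(4-methoxybenzyl)oxy]methyl}-4-(triethylsilyloxy)-7-(trimethylsilyl)hept-6-ynoate
Product: 19 tert-butyl (3S,4S,5S)-5-{[(4-methoxybenzyl)oxy]methyl}-3,4-bis(triethylsilyloxy)-7-(trimethylsilyl)hept-6-ynoate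
Conditions: TESOTf, 2,6-lutidine, CH2Cl2, −78 °C
Reagents that add atoms: triethylsilyl trifluoromethanesulfonate CC[Si](CC)(CC)OS(=O)(=O)C(F)(F)F
Why: Silylation of the C9 hydroxyl blocks retro-aldol pathways in the enolate chemistry that follows and makes the C8 and C9 oxygens removable together in one later step.

**Step 12**
Reactants: 19 tert-butyl (3S,4S,5S)-5-{[(4-methoxybenzyl)oxy]methyl}-3,4-bis(triethylsilyloxy)-7-(trimethylsilyl)hept-6-ynoate; 7 (Z)-5-iodo-4-methylpent-4-enal
Product: 20 tert-butyl (3S,4S,5S)-2-[(Z)-1-hydroxy-5-iodo-4-methylpent-4-en-1-yl]-5-{[(4-methoxybenzyl)oxy]methyl}-3,4-bis(triethylsilyloxy)-7-(trimethylsilyl)hept-6-ynoate (epimer mixture at C10 and C1)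
Conditions: LDA, THF, −78 °C; then 7, −78 °C
Reagents that add atoms: none
Why: Aldol addition of the lithium ester enolate, which is stable at −78 °C despite the β-silyloxy group, to the aldehyde joins C10 to C1; the two new centres need no control because both are erased in the next step.

**Step 13**
Reactants: 20 aldol adduct
Product: 22 tert-butyl (2E,6Z)-7-iodo-6-methyl-2-[(1S,2S,3S)-3-{[(4-methoxybenzyl)oxy]methyl}-1,2-bis(triethylsilyloxy)-5-(trimethylsilyl)pent-4-yn-1-yl]hepta-2,6-dienoate, via mesylate 21 (not isolated)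
Conditions: MsCl, Et3N, CH2Cl2, 0 °C; then DBU, 0 °C → rt
Reagents that add atoms: none
Why: Mesylation followed by DBU-induced E1cB elimination expels the far better leaving group at C1 and should give the conjugated ester as the E isomer (C2 trans to the ester, cis to C9), the geometry favoured by A(1,3) strain in the enolate and by thermodynamics.

**Step 14**
Reactants: 22 PMB-protected dienoate
Product: 23 tert-butyl (2E,6Z)-2-[(1S,2S,3S)-3-(hydroxymethyl)-1,2-bis(triethylsilyloxy)-5-(trimethylsilyl)pent-4-yn-1-yl]-7-iodo-6-methylhepta-2,6-dienoate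
Conditions: DDQ, CH2Cl2/pH 7 buffer, 0 °C
Reagents that add atoms: none
Why: DDQ oxidises the electron-rich PMB ether to an oxocarbenium ion that water hydrolyses, which frees the C6 hydroxyl while silyl ethers, alkenyl iodide, alkyne and enoate stay untouched.

**Step 15**
Reactants: 23 primary alcohol
Product: 24 tert-butyl (2E,6Z)-2-[(1S,2S,3R)-3-formyl-1,2-bis(triethylsilyloxy)-5-(trimethylsilyl)pent-4-yn-1-yl]-7-iodo-6-methylhepta-2,6-dienoate (seco aldehyde)
Conditions: Dess–Martin periodinane, NaHCO3, CH2Cl2, 0 °C → rt; used directly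
Reagents that add atoms: none
Why: Dess–Martin oxidation under buffered, non-basic conditions should give the aldehyde without enolising the α-alkynyl stereocentre C7.

**Step 16**
Reactants: 24 seco aldehyde
Product: 25 tert-butyl (1E,5Z,7R,8S,9S,10S)-7-hydroxy-5-methyl-9,10-bis(triethylsilyloxy)-8-[(trimethylsilyl)ethynyl]cyclodeca-1,5-diene-1-carboxylate (germacrane 6R,7S,8S,9S)
Conditions: CrCl2 (10 equiv), NiCl2 (cat.), DMSO/THF, rt, 2 mM, slow addition
Reagents that add atoms: none
Why: Nozaki–Hiyama–Kishi reaction in which nickel inserts into the C5–I bond with retention of the Z geometry, the alkenylchromium(III) species adds only to the aldehyde, high dilution favours closure of the ten-membered ring, and Felkin–Anh attack anti to the bulky C8 branch (slim alkyne as medium group) should give the 6R carbinol, trans to the C7 alkyne on the ring.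

**Step 17**
Reactants: 25 macrocyclic alcohol
Product: 26 C6 tert-butyldimethylsilyl ether of 25 (germacrane 6R,7S,8S,9S)
Conditions: TBSOTf (1.2 equiv), 2,6-lutidine, CH2Cl2, −78 °C
Reagents that add atoms: tert-butyldimethylsilyl trifluoromethanesulfonate CC(C)(C)[Si](C)(C)OS(=O)(=O)C(F)(F)F
Why: Silylation with a slight excess of TBSOTf at −78 °C is much faster at the hydroxyl than at the tert-butyl ester and masks C6–OH with a group that survives the release and acylation of the C8/C9 diol.

**Step 18**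
Reactants: 26 tris-silyl ether
Product: 27 tert-butyl (1E,5Z,7R,8R,9S,10S)-7-(tert-butyldimethylsilyloxy)-9,10-dihydroxy-5-methyl-8-[(trimethylsilyl)ethynyl]cyclodeca-1,5-diene-1-carboxylate (germacrane 6R,7R,8S,9S)
Conditions: HF·pyridine, pyridine, THF, 0 °C
Reagents that add atoms: none
Why: Triethylsilyl ethers are cleaved by buffered HF·pyridine far faster than the secondary TBS ether or the C-silyl alkyne, so only the C8 and C9 hydroxyls should be released (selective desilylation).

**Step 19**
Reactants: 27 C8/C9 diol; 28 angelic acid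
Product: 30 8,9-bis-O-angeloyl derivative of 27 (germacrane 6R,7R,8S,9S), via mixed anhydride 29 (not isolated)
Conditions: 28 (3 equiv in all), 2,4,6-Cl3C6H2COCl (3 equiv), Et3N, toluene, rt; then 27, toluene, 80 °C
Reagents that add atoms: angelic acid (second equivalent) C/C=C(/C)C(=O)O
Why: Yamaguchi-type acylation through the angelic 2,4,6-trichlorobenzoic mixed anhydride, run without a nucleophilic catalyst, should esterify each of the two secondary hydroxyls with its own molecule of 29 at the angeloyl carbonyl, so that two equivalents of angelic acid are built into 30, and should avoid the Z to E isomerisation that carbodiimide/DMAP methods cause.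

**Step 20**
Reactants: 30 bis-angelate tert-butyl ester
Product: 32 (1E,5Z)-7-(tert-butyldimethylsilyloxy)-9,10-bis(angeloyloxy)-5-methyl-8-[(trimethylsilyl)ethynyl]cyclodeca-1,5-diene-1-carboxylic acid (germacrane 6R,7R,8S,9S), via trimethylsilyl ester 31 (not isolated)
Conditions: TMSOTf, 2,6-lutidine, CH2Cl2, 0 °C; then pH 5 aq. buffer
Reagents that add atoms: none
Why: TMSOTf silylates the ester carbonyl, the tert-butyl group leaves as isobutene (silyl triflate cleavage of tert-butyl esters), and hydrolysis of the labile silyl ester gives the acid without protic acid that could ionise the allylic C6 oxygen.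

**Step 21**
Reactants: 32 silyl-protected acid
Product: 33 ten-membered trans alkynol bis-angelate acid (germacrane 6R,7S,8S,9S; C6–OH, C7–C≡CH)
Conditions: TBAF, AcOH, THF, 0 °C → rt
Reagents that add atoms: none
Why: Buffered fluoride cleaves the O–Si bond at C6 and the C(sp)–Si bond in one operation (fluoride desilylation), and acetic acid keeps the medium from becoming basic enough for acyl migration.

**Step 22**
Reactants: 33 trans alkynol bis-angelate acid; 34 carbon monoxide
Product: 35 CNP0154468.1, 8,9-bis(angeloyloxy)-1(10)E,4Z-germacra-1(10),4,11(13)-trien-12,6-olid-14-oic acid (6R,7S,8S,9S)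
Conditions: CO (7 atm), PdCl2 (10 mol %), PPh3 (20 mol %), SnCl2 (10 mol %), MeCN, 70 °C
Reagents that add atoms: none
Why: Palladium(II) binds the C6 hydroxyl and CO to give an alkoxycarbonyl–palladium species, which adds syn across the pendant alkyne so that C12 bonds to C11 and palladium ends on the terminal carbon, and protonolysis of that alkenyl–Pd bond releases the exo-methylene group and the catalyst. The closest known reaction is the PdCl2/PPh3/SnCl2-catalysed cyclocarbonylation of 3-butyn-1-ols, which turns trans-2-ethynylcyclohexanol into the trans-fused α-methylene-γ-butyrolactone. The lactone ring closes in a 5-exo-dig mode by intramolecular acylpalladation. No stereocentre is formed, because the trans ring fusion is the trans C6–O/C7–alkyne relationship already present and neither centre is touched. The step needs chemoselectivity for one hydroxyl and one alkyne, which the substrate secures because only O6 is homopropargylic (the C14 acid could close only an eight-membered ring) and the angelate and enoate double bonds are not terminal alkynes.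

**Compound list**
1 | prop-2-yn-1-ol (propargyl alcohol) | C#CCO | starting material
2 | bromomagnesium (Z)-3-(bromomagnesio)-2-methylprop-2-en-1-olate (alkenylmagnesium chelate) | Br[Mg]/C=C(/C)CO[Mg]Br | intermediate
3 | (Z)-3-iodo-2-methylprop-2-en-1-ol | OC/C(C)=C\I | intermediate
4 | (Z)-3-bromo-1-iodo-2-methylprop-1-ene | BrC/C(C)=C\I | intermediate
5 | acetaldehyde N,N-dimethylhydrazone | CC=NN(C)C | starting material
6 | (Z)-5-iodo-4-methylpent-4-enal N,N-dimethylhydrazone | CN(C)N=CCC/C(C)=C\I | intermediate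
7 | (Z)-5-iodo-4-methylpent-4-enal | O=CCC/C(C)=C\I | intermediate
8 | (E)-but-2-ene-1,4-diol | OC/C=C/CO | starting material
9 | (E)-4-[(4-methoxybenzyl)oxy]but-2-en-1-ol | OC/C=C/COCc1ccc(OC)cc1 | intermediate
10 | [(2R,3R)-3-{[(4-methoxybenzyl)oxy]methyl}oxiran-2-yl]methanol | OC[C@H]1O[C@@H]1COCc1ccc(OC)cc1 | intermediate
11 | ethynyltrimethylsilane | C#C[Si](C)(C)C | starting material
12 | diethyl[(trimethylsilyl)ethynyl]aluminium | CC[Al](CC)C#C[Si](C)(C)C | intermediate
13 | (2S,3S)-3-{[(4-methoxybenzyl)oxy]methyl}-5-(trimethylsilyl)pent-4-yne-1,2-diol | OC[C@@H](O)[C@@H](C#C[Si](C)(C)C)COCc1ccc(OC)cc1 | intermediate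
14 | (2S,3S)-3-{[(4-methoxybenzyl)oxy]methyl}-1,2-bis(triethylsilyloxy)-5-(trimethylsilyl)pent-4-yne | CC[Si](CC)(CC)OC[C@@H](O[Si](CC)(CC)CC)[C@@H](C#C[Si](C)(C)C)COCc1ccc(OC)cc1 | intermediate
15 | (2S,3S)-3-{[(4-methoxybenzyl)oxy]methyl}-2-(triethylsilyloxy)-5-(trimethylsilyl)pent-4-ynal | O=C[C@@H](O[Si](CC)(CC)CC)[C@@H](C#C[Si](C)(C)C)COCc1ccc(OC)cc1 | intermediate
16 | tert-butyl acetate | CC(=O)OC(C)(C)C | starting material
17 | tert-butyl[(1-tert-butoxyvinyl)oxy]dimethylsilane | C=C(OC(C)(C)C)O[Si](C)(C)C(C)(C)C | intermediate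
18 | tert-butyl (3S,4S,5S)-3-hydroxy-5-{[(4-methoxybenzyl)oxy]methyl}-4-(triethylsilyloxy)-7-(trimethylsilyl)hept-6-ynoate | CC(C)(C)OC(=O)C[C@H](O)[C@@H](O[Si](CC)(CC)CC)[C@@H](C#C[Si](C)(C)C)COCc1ccc(OC)cc1 | intermediate
19 | tert-butyl (3S,4S,5S)-5-{[(4-methoxybenzyl)oxy]methyl}-3,4-bis(triethylsilyloxy)-7-(trimethylsilyl)hept-6-ynoate | CC(C)(C)OC(=O)C[C@H](O[Si](CC)(CC)CC)[C@@H](O[Si](CC)(CC)CC)[C@@H](C#C[Si](C)(C)C)COCc1ccc(OC)cc1 | intermediate
20 | tert-butyl (3S,4S,5S)-2-[(Z)-1-hydroxy-5-iodo-4-methylpent-4-en-1-yl]-5-{[(4-methoxybenzyl)oxy]methyl}-3,4-bis(triethylsilyloxy)-7-(trimethylsilyl)hept-6-ynoate (epimers at C10 and C1) | I/C=C(/C)CCC(O)C(C(=O)OC(C)(C)C)[C@H](O[Si](CC)(CC)CC)[C@@H](O[Si](CC)(CC)CC)[C@@H](C#C[Si](C)(C)C)COCc1ccc(OC)cc1 | intermediate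
21 | methanesulfonate of 20 at the C1 hydroxyl | I/C=C(/C)CCC(OS(C)(=O)=O)C(C(=O)OC(C)(C)C)[C@H](O[Si](CC)(CC)CC)[C@@H](O[Si](CC)(CC)CC)[C@@H](C#C[Si](C)(C)C)COCc1ccc(OC)cc1 | intermediate
22 | tert-butyl (2E,6Z)-7-iodo-6-methyl-2-[(1S,2S,3S)-3-{[(4-methoxybenzyl)oxy]methyl}-1,2-bis(triethylsilyloxy)-5-(trimethylsilyl)pent-4-yn-1-yl]hepta-2,6-dienoate | I/C=C(/C)CC/C=C(/C(=O)OC(C)(C)C)[C@H](O[Si](CC)(CC)CC)[C@@H](O[Si](CC)(CC)CC)[C@@H](C#C[Si](C)(C)C)COCc1ccc(OC)cc1 | intermediate
23 | tert-butyl (2E,6Z)-2-[(1S,2S,3S)-3-(hydroxymethyl)-1,2-bis(triethylsilyloxy)-5-(trimethylsilyl)pent-4-yn-1-yl]-7-iodo-6-methylhepta-2,6-dienoate | I/C=C(/C)CC/C=C(/C(=O)OC(C)(C)C)[C@H](O[Si](CC)(CC)CC)[C@@H](O[Si](CC)(CC)CC)[C@@H](C#C[Si](C)(C)C)CO | intermediate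
24 | tert-butyl (2E,6Z)-2-[(1S,2S,3R)-3-formyl-1,2-bis(triethylsilyloxy)-5-(trimethylsilyl)pent-4-yn-1-yl]-7-iodo-6-methylhepta-2,6-dienoate | I/C=C(/C)CC/C=C(/C(=O)OC(C)(C)C)[C@H](O[Si](CC)(CC)CC)[C@@H](O[Si](CC)(CC)CC)[C@@H](C#C[Si](C)(C)C)C=O | intermediate
25 | tert-butyl (1E,5Z,7R,8S,9S,10S)-7-hydroxy-5-methyl-9,10-bis(triethylsilyloxy)-8-[(trimethylsilyl)ethynyl]cyclodeca-1,5-diene-1-carboxylate | O[C@@H]1/C=C(/C)CC/C=C(/C(=O)OC(C)(C)C)[C@H](O[Si](CC)(CC)CC)[C@@H](O[Si](CC)(CC)CC)[C@H]1C#C[Si](C)(C)C | intermediate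
26 | tert-butyl (1E,5Z,7R,8S,9S,10S)-7-(tert-butyldimethylsilyloxy)-5-methyl-9,10-bis(triethylsilyloxy)-8-[(trimethylsilyl)ethynyl]cyclodeca-1,5-diene-1-carboxylate | CC(C)(C)[Si](C)(C)O[C@@H]1/C=C(/C)CC/C=C(/C(=O)OC(C)(C)C)[C@H](O[Si](CC)(CC)CC)[C@@H](O[Si](CC)(CC)CC)[C@H]1C#C[Si](C)(C)C | intermediate
27 | tert-butyl (1E,5Z,7R,8R,9S,10S)-7-(tert-butyldimethylsilyloxy)-9,10-dihydroxy-5-methyl-8-[(trimethylsilyl)ethynyl]cyclodeca-1,5-diene-1-carboxylate | CC(C)(C)[Si](C)(C)O[C@@H]1/C=C(/C)CC/C=C(/C(=O)OC(C)(C)C)[C@H](O)[C@@H](O)[C@H]1C#C[Si](C)(C)C | intermediate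
28 | angelic acid, (Z)-2-methylbut-2-enoic acid | C/C=C(/C)C(=O)O | starting material
29 | angelic 2,4,6-trichlorobenzoic anhydride | C/C=C(/C)C(=O)OC(=O)c1c(Cl)cc(Cl)cc1Cl | intermediate
30 | tert-butyl (1E,5Z,7R,8R,9S,10S)-9,10-bis(angeloyloxy)-7-(tert-butyldimethylsilyloxy)-5-methyl-8-[(trimethylsilyl)ethynyl]cyclodeca-1,5-diene-1-carboxylate | CC(C)(C)[Si](C)(C)O[C@@H]1/C=C(/C)CC/C=C(/C(=O)OC(C)(C)C)[C@H](OC(=O)/C(C)=C\C)[C@@H](OC(=O)/C(C)=C\C)[C@H]1C#C[Si](C)(C)C | intermediate
31 | trimethylsilyl ester corresponding to 30 | CC(C)(C)[Si](C)(C)O[C@@H]1/C=C(/C)CC/C=C(/C(=O)O[Si](C)(C)C)[C@H](OC(=O)/C(C)=C\C)[C@@H](OC(=O)/C(C)=C\C)[C@H]1C#C[Si](C)(C)C | intermediate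
32 | (1E,5Z,7R,8R,9S,10S)-9,10-bis(angeloyloxy)-7-(tert-butyldimethylsilyloxy)-5-methyl-8-[(trimethylsilyl)ethynyl]cyclodeca-1,5-diene-1-carboxylic acid | CC(C)(C)[Si](C)(C)O[C@@H]1/C=C(/C)CC/C=C(/C(=O)O)[C@H](OC(=O)/C(C)=C\C)[C@@H](OC(=O)/C(C)=C\C)[C@H]1C#C[Si](C)(C)C | intermediate
33 | (1E,5Z,7R,8S,9S,10S)-9,10-bis(angeloyloxy)-8-ethynyl-7-hydroxy-5-methylcyclodeca-1,5-diene-1-carboxylic acid | O[C@@H]1/C=C(/C)CC/C=C(/C(=O)O)[C@H](OC(=O)/C(C)=C\C)[C@@H](OC(=O)/C(C)=C\C)[C@H]1C#C | intermediate
34 | carbon monoxide | [C-]#[O+] | starting material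
35 | CNP0154468.1, (6R,7S,8S,9S)-8,9-bis(angeloyloxy)-1(10)E,4Z-germacra-1(10),4,11(13)-trien-12,6-olid-14-oic acid | C=C1C(=O)O[C@@H]2/C=C(/C)CC/C=C(/C(=O)O)[C@H](OC(=O)/C(C)=C\C)[C@@H](OC(=O)/C(C)=C\C)[C@@H]12 | target

**Step count**
Total: 22 steps. Longest linear sequence: 18 steps (steps 4–8 and 10–22, from 8); steps 1–3 and step 9 are side branches.

**Steps most likely to fail**

Step 16 (Ni/Cr ring closure). The alkenylchromium may add to the other face of the aldehyde, since the facial preference inside a forming ten-membered ring is hard to predict, so that the C6 epimer dominates. The fallback sets out from 24 and lets the same ring closure deliver the 6-epi alcohol F1. C6 is then inverted by a Mitsunobu reaction with chloroacetic acid (PPh3, DIAD, toluene, 0 °C) to the 6R chloroacetate F2. The chloroacetyl group is removed with thiourea and NaHCO3 in ethanol, which spares the silyl groups and the tert-butyl ester, and the route is rejoined at 25. The stereocentre is then set by SN2 inversion and no longer by the facial preference of the C–C bond formation.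

Step 22 (cyclocarbonylation). Acylpalladation inside the congested ten-membered ring may be slow, so that hydration or oligomerisation of the terminal alkyne and palladium-induced ionisation of the allylic C6 oxygen compete. The fallback sets out from 33: Markovnikov bromoboration with B-bromo-9-BBN (in excess, because the hydroxyl and the acid are borylated in the flask and set free again on work-up; CH2Cl2, 0 °C) and protonolysis with acetic acid give the 2-bromoalkene F3, with bromine on C11. Pd(0)-catalysed carbonylative lactonisation (Pd(PPh3)4, CO 1 atm, Et3N, MeCN, 60 °C; oxidative addition, CO insertion, capture of the acylpalladium by O6) then closes the same lactone and arrives at 35.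

Step 19 (bis-angeloylation). Acylation of the two hindered vicinal hydroxyls may be slower than Z to E isomerisation of the activated angeloyl unit (tiglate formation), or may stop at the mono-ester. The fallback sets out from 27: both hydroxyls are esterified with 2-[bis(2,2,2-trifluoroethoxy)phosphoryl]propanoic acid (DCC, DMAP, CH2Cl2) to the bis-phosphonate F4. Each Z-2-methylbut-2-enoate is then built in place by Still–Gennari olefination with acetaldehyde (KHMDS, 18-crown-6, THF, −78 °C), and the route is rejoined at 30.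

**Further compounds**
F1 | step 16 | C6 epimer of 25, tert-butyl (1E,5Z,7S,8S,9S,10S)-7-hydroxy-5-methyl-9,10-bis(triethylsilyloxy)-8-[(trimethylsilyl)ethynyl]cyclodeca-1,5-diene-1-carboxylate | O[C@H]1/C=C(/C)CC/C=C(/C(=O)OC(C)(C)C)[C@H](O[Si](CC)(CC)CC)[C@@H](O[Si](CC)(CC)CC)[C@H]1C#C[Si](C)(C)C
F2 | step 16 | 6-O-chloroacetyl derivative of 25 (C6 configured as in 25) | ClCC(=O)O[C@@H]1/C=C(/C)CC/C=C(/C(=O)OC(C)(C)C)[C@H](O[Si](CC)(CC)CC)[C@@H](O[Si](CC)(CC)CC)[C@H]1C#C[Si](C)(C)C
F3 | step 22 | analogue of 33 with a 1-bromovinyl group on C7 in place of ethynyl | O[C@@H]1/C=C(/C)CC/C=C(/C(=O)O)[C@H](OC(=O)/C(C)=C\C)[C@@H](OC(=O)/C(C)=C\C)[C@H]1C(Br)=C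
F4 | step 19 | 8,9-bis-O-{2-[bis(2,2,2-trifluoroethoxy)phosphoryl]propanoyl} derivative of 27 (epimers at the phosphonate carbons) | CC(C)(C)[Si](C)(C)O[C@@H]1/C=C(/C)CC/C=C(/C(=O)OC(C)(C)C)[C@H](OC(=O)C(C)P(=O)(OCC(F)(F)F)OCC(F)(F)F)[C@@H](OC(=O)C(C)P(=O)(OCC(F)(F)F)OCC(F)(F)F)[C@H]1C#C[Si](C)(C)C
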